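The target is cut at the C8–O4' ether bond and the C7–OH bond, which reveals two molecules of one phenol, (E)-4-propenylsyringol, plus water. The key step exploits that ring A and ring B are the same 3,5-dimethoxy-4-oxyphenyl unit, that C3, C5, C3' and C5' all carry OMe (no 8-5' coupling), and that C7/C8 are the former alkene carbons of one monomer. In one operation a laccase generates phenoxyl radicals, a dirigent protein joins C8 of one to O4' of the other on a defined face, and water adds to C7 of the quinone methide, setting both stereocentres. The precursor is the geometrically pure (E)-propenylphenol, made by one isomerization.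

Key step: step 2

Numbering used: ring A carries the free OH, C7 is the carbinol carbon, C8 the methyl-bearing carbon (C9 its methyl), ring B carries the intact propenyl group and O4' is its ether oxygen.

Remark on the chemistry: 4-allyl-2,6-dimethoxyphenol is taken as a purchasable flavour chemical; the target (C22H28O7) equals two monomers (C11H14O3) plus one oxygen atom, so the key step is an oxidation in which two hydrogen atoms go to O2 and the C7 oxygen comes from water, and the SMILES reads as 7R,8S, the erythro series.

Step 1
Reactants: 1 4-allyl-2,6-dimethoxyphenol
Product: 2 (E)-2,6-dimethoxy-4-(prop-1-en-1-yl)phenol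
Conditions: RhCl3·3H2O (cat.), EtOH, reflux, N2; then chromatography on SiO2/AgNO3 or recrystallization
Reagents that add atoms: none
Why: Olefin isomerization by a rhodium hydride (hydrometalation, then β-hydride elimination) moves the terminal double bond one carbon into conjugation with the electron-rich ring, the (E)-alkene being the thermodynamically preferred geometry, and the purification removes residual (Z)-isomer because ring B of the target keeps this side chain unchanged.

Step 2
Reactants: 2 (E)-2,6-dimethoxy-4-(prop-1-en-1-yl)phenol (two molecules)
Product: 5 (1R,2S)-1-(4-hydroxy-3,5-dimethoxyphenyl)-2-{2,6-dimethoxy-4-[(E)-prop-1-en-1-yl]phenoxy}propan-1-ol, via phenoxyl radical 3 (not isolated), via (8S)-quinone methide 4 (not isolated)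
Conditions: laccase (Trametes versicolor, cat.), 8-O-4'-directing dirigent protein, air (O2), NaOAc buffer pH 5/acetone, 20 °C, stopped at partial conversion; EtOAc extraction, SiO2 chromatography
Reagents that add atoms: water, O
Why: Proposed new method: laccase takes one electron from the phenol of 2 and hands it to O2, the dirigent protein (which has no redox function) holds two radicals 3 so that O4' of one bonds to the si face of C8 of the other, and water then adds to C7 of the ring A quinone methide 4, which restores the aromatic ring. The closest known reaction types are the racemic laccase- or peroxidase-mediated 8-O-4' dehydrodimerization of 4-propenylphenols and the enantioselective 8-8' coupling of coniferyl alcohol radicals under dirigent-protein control; a protein that steers 8-O-4' pairing is not available and would have to come from screening of dirigent homologues or from reshaping the two binding pockets of a pinoresinol-forming one, which is why the step is a proposal. No ring is closed. C8 (S) is set by the protein, which decides the face of C8 that meets O4'; C7 (R) is set by the substrate, since water should add anti to the bulky 2,6-dimethoxyaryloxy group in the conformer of 4 that keeps C8–H in the plane of the quinone methide (allylic 1,3-strain), which leads to the erythro isomer. The step needs 8-O-4' pairing over 8-8' and 8-5' pairing and dimer over oligomer: the OMe groups on C3 and C5 of each ring leave no free ortho carbon for 8-5' products, the protein has to suppress 8-8' pairing, and the ring A phenol of 5 lacks the conjugated side chain and should be oxidized less readily than 2, so the run is stopped early and 2 is recycled.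

Compound list
1 | 4-allyl-2,6-dimethoxyphenol | C=CCc1cc(OC)c(O)c(OC)c1 | starting material
2 | (E)-2,6-dimethoxy-4-(prop-1-en-1-yl)phenol | C/C=C/c1cc(OC)c(O)c(OC)c1 | intermediate
3 | 2,6-dimethoxy-4-[(E)-prop-1-en-1-yl]phenoxyl radical | C/C=C/c1cc(OC)c([O])c(OC)c1 | intermediate
4 | (8S)-quinone methide: 4-[(2S)-2-{2,6-dimethoxy-4-[(E)-prop-1-en-1-yl]phenoxy}propylidene]-2,6-dimethoxycyclohexa-2,5-dien-1-one | C/C=C/c1cc(OC)c(O[C@@H](C)C=C2C=C(OC)C(=O)C(OC)=C2)c(OC)c1 | intermediate
5 | (1R,2S)-1-(4-hydroxy-3,5-dimethoxyphenyl)-2-{2,6-dimethoxy-4-[(E)-prop-1-en-1-yl]phenoxy}propan-1-ol, the (7R,8S)-erythro 8-O-4' dimer | C/C=C/c1cc(OC)c(O[C@@H](C)[C@H](O)c2cc(OC)c(O)c(OC)c2)c(OC)c1 | target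

Total step count: 2
Longest linear sequence: 2 steps

Steps most likely to fail (the route has only two steps, so both are ranked and there is no third step to rank):

1. Step 2 (carries the label).
- What may go wrong: radical pairing outside the protein, which would mean no facial control at C8 and competing 8-8' pairing; weak anti selectivity in the water addition at C7; further oxidation of the product phenol with chain growth.
- Fallback (known chemistry), setting out from 2: horseradish peroxidase and H2O2 in acetone/aqueous buffer (pH 4–5), without any chiral protein, should dimerize 2 through radical 3 and through both enantiomers of the quinone methide, 4 and the (8R)-quinone methide F1. Water addition should then give the erythro alcohol as a racemate, that is 5 together with its (1S,2R)-enantiomer F2. Silica chromatography would remove threo and 8-8' products, and preparative HPLC on a chiral stationary phase (cellulose tris(3,5-dimethylphenylcarbamate)) would separate 5 from F2. The fallback comes back to the route at 5. The same HPLC method would serve to check, and if needed to raise, the enantiomeric purity of material from the main step.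

2. Step 1.
- What may go wrong: incomplete migration of the double bond, an (E)/(Z) mixture of the free phenol that resists separation, and air oxidation of the electron-rich propenylphenol or slowing of the catalyst by its free OH.
- Fallback, setting out from 1: acetylation (Ac2O, pyridine) would give 4-allyl-2,6-dimethoxyphenyl acetate F3. Isomerization of this ester under neutral conditions with RuHCl(CO)(PPh3)3 (cat.) in toluene at 80 °C should give (E)-2,6-dimethoxy-4-(prop-1-en-1-yl)phenyl acetate F4. As a non-phenolic ester, F4 cannot be oxidized to a phenoxyl radical and is expected to be freed from the (Z)-isomer by recrystallization. Methanolysis with catalytic K2CO3 in MeOH under N2 comes back to the route at 2.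

Further compounds
F1 | step 2 | (8R)-quinone methide: 4-[(2R)-2-{2,6-dimethoxy-4-[(E)-prop-1-en-1-yl]phenoxy}propylidene]-2,6-dimethoxycyclohexa-2,5-dien-1-one | C/C=C/c1cc(OC)c(O[C@H](C)C=C2C=C(OC)C(=O)C(OC)=C2)c(OC)c1
F2 | step 2 | (1S,2R)-1-(4-hydroxy-3,5-dimethoxyphenyl)-2-{2,6-dimethoxy-4-[(E)-prop-1-en-1-yl]phenoxy}propan-1-ol | C/C=C/c1cc(OC)c(O[C@H](C)[C@@H](O)c2cc(OC)c(O)c(OC)c2)c(OC)c1
F3 | step 1 | 4-allyl-2,6-dimethoxyphenyl acetate | C=CCc1cc(OC)c(OC(C)=O)c(OC)c1
F4 | step 1 | (E)-2,6-dimethoxy-4-(prop-1-en-1-yl)phenyl acetate | C/C=C/c1cc(OC)c(OC(C)=O)c(OC)c1
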